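The dihydrobenzofuran ring (O1, C2, C3, C3a, C7a) is traced back to the six-membered pyranone ring of a (2S)-flavanone. In the key step trivalent iodine in trimethyl orthoformate drives ring A carbon C4a from the ketone carbon C4 to C3. This single operation contracts the ring, converts the expelled C4 into the C3 methyl ester and relays C2 to C3 (trans). It exploits the vicinal pair C2(aryl)–O1 and C3(CO2Me)–C3a. Beforehand the same ketone steers rhodium to the peri C5–H for union with a danshensu acrylate and activates C2 for enantioselective arylation. The precursor is thus a peracetylated 5-alkenyl-8-oxyflavanone.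

Key step: step 8

Assumption: the sense of induction of the palladium/pyridine-oxazoline catalyst in step 7 is carried over from cyclic enones, which calls for the (R)-ligand to reach (2S); if this substrate responds in the opposite sense, the (S)-ligand is used.
Remark on numbering: chromone/flavanone numbering (O1, C2, C3, C4, C4a, C5 to C8, C8a) applies up to compound 15, and benzofuran numbering from compound 16 on (C4a becomes C3a, C5 becomes C4, C8 becomes C7, C8a becomes C7a).

Step 1
Reactants: 1 2',3'-dihydroxyacetophenone
Product: 3 8-hydroxy-4H-chromen-4-one, via enaminone 2 (not isolated)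
Conditions: Me2NCH(OMe)2 (3 equiv), toluene, 90 °C; concentrate; then conc. HCl, CH2Cl2, 40 °C
Reagents that add atoms: N,N-dimethylformamide dimethyl acetal, COC(OC)N(C)C
Why: Condensation of the amide acetal with the methyl ketone gives enaminone 2, and acid then triggers 6-endo-trig addition of the ortho phenol and loss of dimethylamine (enaminone route to chromones), while any amide acetal exchanged onto the catechol oxygens is hydrolysed in the same acid stage.

Step 2
Reactants: 3 8-hydroxy-4H-chromen-4-one
Product: 4 4-oxo-4H-chromen-8-yl acetate (8-acetoxychromone)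
Conditions: Ac2O, pyridine, CH2Cl2, 0 °C to rt
Reagents that add atoms: acetic anhydride, CC(=O)OC(C)=O
Why: Standard O-acetylation of the only free phenol gives an acetate that is inert to the later oxidants and keeps ring A from being attacked by trivalent iodine.

Step 3
Reactants: 5 sodium danshensu, sodium (R)-3-(3,4-dihydroxyphenyl)-2-hydroxypropanoate
Product: 6 2,2,2-trichloroethyl (R)-3-(3,4-dihydroxyphenyl)-2-hydroxypropanoate
Conditions: Cl3CCH2OH (5 equiv), TsOH·H2O (1.1 equiv), toluene, reflux, Dean–Stark trap, N2
Reagents that add atoms: 2,2,2-trichloroethanol, OCC(Cl)(Cl)Cl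
Why: Fischer esterification with azeotropic removal of water does not touch the C–O bond of the stereocentre, so the bought (R) configuration is kept, and the trichloroethyl ester is stable to acid, silver salts, divalent palladium and trivalent iodine yet falls to zinc.

Step 4
Reactants: 6 2,2,2-trichloroethyl (R)-3-(3,4-dihydroxyphenyl)-2-hydroxypropanoate
Product: 8 2,2,2-trichloroethyl (R)-2-(acryloyloxy)-3-(3,4-diacetoxyphenyl)propanoate, via diacetate 7 (not isolated)
Conditions: Ac2O (2.05 equiv), Et3N (2.2 equiv), CH2Cl2, −10 °C; then CH2=CHCOCl (1.3 equiv), Et3N (1.5 equiv), BHT (trace), −10 to 0 °C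
Reagents that add atoms: acetic anhydride, CC(=O)OC(C)=O; acryloyl chloride, C=CC(=O)Cl
Why: With Et3N and no acyl-transfer catalyst the two acidic phenols are acetylated far faster than the deactivated secondary α-hydroxy ester, which is then acylated in the same flask by the more reactive acryloyl chloride (chemoselective one-pot acylation) without involving the stereocentre.

Step 5
Reactants: 9 1,2-phenylene diacetate (catechol diacetate)
Product: 11 (3,4-diacetoxyphenyl)boronic acid, via pinacol boronate 10 (not isolated)
Conditions: [Ir(OMe)(cod)]2 (1 mol %), 4,4'-di-tert-butyl-2,2'-bipyridine (2 mol %), B2pin2 (0.55 equiv), THF, 80 °C; then NaIO4, 1 M HCl, THF–H2O, rt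
Reagents that add atoms: bis(pinacolato)diboron, CC1(C)OB(OC1(C)C)B1OC(C)(C)C(C)(C)O1; water, O
Why: Sterically governed iridium-catalysed C–H borylation of a 1,2-disubstituted arene takes place only at C4, and periodate cleavage of the pinacol in dilute acid (one-pot borylation and oxidative hydrolysis) frees the boronic acid without touching the aryl acetates.

Step 6
Reactants: 4 8-acetoxychromone; 8 2,2,2-trichloroethyl (R)-2-(acryloyloxy)-3-(3,4-diacetoxyphenyl)propanoate
Product: 12 2,2,2-trichloroethyl (R)-2-{[(E)-3-(8-acetoxy-4-oxo-4H-chromen-5-yl)acryloyl]oxy}-3-(3,4-diacetoxyphenyl)propanoate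
Conditions: [Cp*RhCl2]2 (2.5 mol %), AgSbF6 (10 mol %), AgOAc (2.2 equiv), ClCH2CH2Cl, 100 °C, sealed tube
Reagents that add atoms: none
Why: In this ketone-directed oxidative C–H olefination (Fujiwara–Moritani type, trivalent rhodium) the C4 carbonyl oxygen guides Cp*Rh to the only peri C–H (C5) through a five-membered rhodacycle, syn insertion of the acrylate and β-hydride elimination give the (E)-alkene, and AgOAc is chosen as oxidant so that no monovalent copper meets the CCl3 group.

Step 7
Reactants: 12 chromone cinnamate from step 6; 11 (3,4-diacetoxyphenyl)boronic acid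
Product: 13 2,2,2-trichloroethyl (R)-2-({(E)-3-[(2S)-8-acetoxy-2-(3,4-diacetoxyphenyl)-4-oxochroman-5-yl]acryloyl}oxy)-3-(3,4-diacetoxyphenyl)propanoate
Conditions: Pd(OCOCF3)2 (10 mol %), (R)-4-tert-butyl-2-(pyridin-2-yl)-4,5-dihydrooxazole (12 mol %), NH4PF6 (30 mol %), H2O (5 equiv), ClCH2CH2Cl, 60 °C, argon
Reagents that add atoms: none
Why: In this enantioselective conjugate addition of an arylboronic acid to a chromone under cationic divalent palladium, the tert-butyl group of the pyridine-oxazoline ligand decides which face of C2 inserts into the Pd–aryl bond and so sets (2S), protonolysis of the palladium enolate needs no base so the flavanone does not ring-open, and the acyclic β-aryl enoate is a much poorer acceptor than the chromone.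

Step 8
Reactants: 13 (2S)-flavanone from step 7
Product: 16 methyl (2S,3S)-7-acetoxy-2-(3,4-diacetoxyphenyl)-4-[(E)-3-{[(R)-3-(3,4-diacetoxyphenyl)-1-oxo-1-(2,2,2-trichloroethoxy)propan-2-yl]oxy}-3-oxoprop-1-en-1-yl]-2,3-dihydrobenzofuran-3-carboxylate, via methyl enol ether 14 (not isolated), via iodanyl ketal 15 (not isolated)
Conditions: PhI(OAc)2 (1.2 equiv), H2SO4 (0.5 equiv), HC(OMe)3, 0 °C to rt, short reaction time; then H2O, aq. NaHCO3
Reagents that add atoms: trimethyl orthoformate, COC(OC)OC; water (work-up), O; (diacetoxyiodo)benzene, CC(=O)O[I](OC(C)=O)c1ccccc1 (atoms in 15 only)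
Why: Acid and orthoformate convert the C4 ketone into enol ether 14, PhI(OAc)2 attacks its C3 on the face anti to the C2 aryl group and methanol caps C4 to give ketal 15, in whose diequatorial half-chair the C4–C4a bond lies antiperiplanar to the C3–I bond, so that C4a migrates to C3 as iodobenzene leaves and the resulting dimethoxycarbenium ion is hydrolysed to the methyl ester. This is the known oxidative 1,2-aryl-shift ring contraction of flavanones to methyl trans-2-aryl-2,3-dihydrobenzofuran-3-carboxylates by trivalent iodine in trimethyl orthoformate, the cyclic version of the aryl ketone to arylacetate rearrangement. The five-membered ring is closed by backside (3-exo-tet, phenonium-like) attack of the ipso carbon C4a on C3 while the C4–C4a bond breaks, which is a 1,2-shift within the ring and not a cyclisation of an open chain. C2 is untouched and stays (S), and C3 is set by substrate control, because anti iodination followed by inversion at C3 places the expelled C4 trans to the C2 aryl group, which corresponds to (3S) and is also the thermodynamic arrangement. The step must prefer migration of C4a over a shift of ring B from C2 to C3, dehydrogenation and methoxy capture at C3, and this is secured by the O1 lone pair ortho to C4a (stabilised phenonium), by the two acetates on ring B (low migratory aptitude, no ionisation of C2–O1 and hence no racemisation) and by relief of peri strain between the C4 ketal and the C5 alkenyl group. The acetylated arenes and the electron-poor cinnamate are inert to the oxidant, so the enol ether is the only competent nucleophile.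

Step 9
Reactants: 16 protected monomethyl lithospermate from step 8
Product: 18 monomethyl lithospermate, via pentaacetate acid 17 (not isolated)
Conditions: Zn dust (10 equiv), NH4OAc (10 equiv), THF–H2O, rt, argon; then MeOH, rt; work-up at pH 3, reversed-phase chromatography
Reagents that add atoms: none
Why: Zinc reductively fragments the trichloroethyl ester (loss of 1,1-dichloroethene) and ammonium acetate then mediates methanolysis of the five aryl acetates only, both at near-neutral pH under reducing conditions, so that the methyl ester, the secondary cinnamate ester, the alkene, the catechols and the epimerisable C3 are left alone.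

Compound list
1 | 2',3'-dihydroxyacetophenone | CC(=O)c1cccc(O)c1O | starting material
2 | (E)-1-(2,3-dihydroxyphenyl)-3-(dimethylamino)prop-2-en-1-one | CN(C)/C=C/C(=O)c1cccc(O)c1O | intermediate
3 | 8-hydroxy-4H-chromen-4-one | O=c1ccoc2c(O)cccc12 | intermediate
4 | 4-oxo-4H-chromen-8-yl acetate | CC(=O)Oc1cccc2c(=O)ccoc12 | intermediate
5 | sodium (R)-3-(3,4-dihydroxyphenyl)-2-hydroxypropanoate (sodium danshensu) | [Na+].[O-]C(=O)[C@H](O)Cc1ccc(O)c(O)c1 | starting material
6 | 2,2,2-trichloroethyl (R)-3-(3,4-dihydroxyphenyl)-2-hydroxypropanoate | O=C(OCC(Cl)(Cl)Cl)[C@H](O)Cc1ccc(O)c(O)c1 | intermediate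
7 | 2,2,2-trichloroethyl (R)-3-(3,4-diacetoxyphenyl)-2-hydroxypropanoate | O=C(OCC(Cl)(Cl)Cl)[C@H](O)Cc1ccc(OC(C)=O)c(OC(C)=O)c1 | intermediate
8 | 2,2,2-trichloroethyl (R)-2-(acryloyloxy)-3-(3,4-diacetoxyphenyl)propanoate | C=CC(=O)O[C@H](Cc1ccc(OC(C)=O)c(OC(C)=O)c1)C(=O)OCC(Cl)(Cl)Cl | intermediate
9 | 1,2-phenylene diacetate | CC(=O)Oc1ccccc1OC(C)=O | starting material
10 | 4-(4,4,5,5-tetramethyl-1,3,2-dioxaborolan-2-yl)-1,2-phenylene diacetate | CC(=O)Oc1ccc(B2OC(C)(C)C(C)(C)O2)cc1OC(C)=O | intermediate
11 | (3,4-diacetoxyphenyl)boronic acid | CC(=O)Oc1ccc(B(O)O)cc1OC(C)=O | intermediate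
12 | 8-acetoxychromone carrying at C5 the (E)-acrylate of the protected (R)-danshensu | CC(=O)Oc1ccc(/C=C/C(=O)O[C@H](Cc2ccc(OC(C)=O)c(OC(C)=O)c2)C(=O)OCC(Cl)(Cl)Cl)c2c(=O)ccoc12 | intermediate
13 | (2S)-8-acetoxy-2-(3,4-diacetoxyphenyl)flavanone carrying the same C5 side chain | O=C1C[C@@H](c2ccc(OC(C)=O)c(OC(C)=O)c2)Oc2c(OC(C)=O)ccc(/C=C/C(=O)O[C@H](Cc3ccc(OC(C)=O)c(OC(C)=O)c3)C(=O)OCC(Cl)(Cl)Cl)c21 | intermediate
14 | (2S)-4-methoxy-2H-chromene (methyl enol ether of 13) | COC1=C[C@@H](c2ccc(OC(C)=O)c(OC(C)=O)c2)Oc2c(OC(C)=O)ccc(/C=C/C(=O)O[C@H](Cc3ccc(OC(C)=O)c(OC(C)=O)c3)C(=O)OCC(Cl)(Cl)Cl)c21 | intermediate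
15 | (2R,3R)-trans-3-[acetoxy(phenyl)iodanyl]-4,4-dimethoxyflavan (the C2 descriptor changes by priority only) | COC1(OC)[C@H]([I](OC(C)=O)c2ccccc2)[C@@H](c2ccc(OC(C)=O)c(OC(C)=O)c2)Oc2c(OC(C)=O)ccc(/C=C/C(=O)O[C@H](Cc3ccc(OC(C)=O)c(OC(C)=O)c3)C(=O)OCC(Cl)(Cl)Cl)c21 | intermediate
16 | pentaacetyl monomethyl lithospermate 2,2,2-trichloroethyl ester, (2S,3S) and (R) | COC(=O)[C@H]1c2c(/C=C/C(=O)O[C@H](Cc3ccc(OC(C)=O)c(OC(C)=O)c3)C(=O)OCC(Cl)(Cl)Cl)ccc(OC(C)=O)c2O[C@@H]1c1ccc(OC(C)=O)c(OC(C)=O)c1 | intermediate
17 | pentaacetyl monomethyl lithospermate (free acid) | COC(=O)[C@H]1c2c(/C=C/C(=O)O[C@H](Cc3ccc(OC(C)=O)c(OC(C)=O)c3)C(=O)O)ccc(OC(C)=O)c2O[C@@H]1c1ccc(OC(C)=O)c(OC(C)=O)c1 | intermediate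
18 | monomethyl lithospermate | COC(=O)[C@H]1c2c(/C=C/C(=O)O[C@H](Cc3ccc(O)c(O)c3)C(=O)O)ccc(O)c2O[C@@H]1c1ccc(O)c(O)c1 | target

Total step count: 9
Longest linear sequence: 6 (steps 1, 2, 6, 7, 8, 9; equally steps 3, 4, 6, 7, 8, 9)

Steps most likely to fail

Step 8.
- **What may go wrong:** The ketone, crowded by the peri alkenyl group, may be slow to form the enol ether. Iodination from the wrong face, or reaction through a diaxial conformer, may divert material into dehydrogenation or into migration of ring B. Slow acid methanolysis may strip an acetate and expose a phenol to the oxidant.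

Step 7.
- **What may go wrong:** Insertion into the peri-substituted chromone may be sluggish. The aryl-palladium species may add to the cinnamate instead, and facial selectivity may be poor next to the bulky C5 group.
- **Fallback:** The stereocentre is set before the side chain is present.
- **Bromide:** Setting out from 3, NBS in MeCN at 0 °C should brominate para to the free phenol to give 5-bromo-8-hydroxychromone F1. Ac2O and pyridine then give 5-bromo-8-acetoxychromone F2.
- **Arylation:** The same palladium-catalysed arylation with 11, now on a substrate with a single acceptor, should give the (2S)-bromoflavanone triacetate F3.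
- **Side chain:** A Heck reaction of F3 with acrylate 8 (Pd(OAc)2, P(o-tol)3, NaOAc, DMF, 90 °C) attaches the side chain; acetate is too weak a base to open the flavanone.
- **Return:** The route is rejoined at 13, and step 6 is bypassed as well.

Step 6.
- **What may go wrong:** At 100 °C the elaborate acrylate 8 may polymerise or its lactate stereocentre may erode, and turnover with a weakly coordinating ketone may stay low when the alkene cannot be used in excess.
- **Fallback:** The fragments are joined by esterification instead of by C–H coupling.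
- **Olefination:** Setting out from 4, the same rhodium-catalysed olefination is run with an excess of cheap tert-butyl acrylate to give tert-butyl (E)-3-(8-acetoxy-4-oxo-4H-chromen-5-yl)acrylate F4.
- **Acid:** TFA in CH2Cl2 then frees (E)-3-(8-acetoxy-4-oxo-4H-chromen-5-yl)acrylic acid F5.
- **Esterification:** A Steglich esterification (EDC·HCl, catalytic DMAP, CH2Cl2, 0 °C) couples F5 with alcohol 7, which is isolated for this purpose after the first stage of step 4.
- **Return:** The route is rejoined at 12.

Further compounds
F1 | step 7 | 5-bromo-8-hydroxy-4H-chromen-4-one | O=c1ccoc2c(O)ccc(Br)c12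
F2 | step 7 | 5-bromo-4-oxo-4H-chromen-8-yl acetate | CC(=O)Oc1ccc(Br)c2c(=O)ccoc12
F3 | step 7 | (2S)-8-acetoxy-5-bromo-2-(3,4-diacetoxyphenyl)chroman-4-one | O=C1C[C@@H](c2ccc(OC(C)=O)c(OC(C)=O)c2)Oc2c(OC(C)=O)ccc(Br)c21
F4 | step 6 | tert-butyl (E)-3-(8-acetoxy-4-oxo-4H-chromen-5-yl)acrylate | CC(=O)Oc1ccc(/C=C/C(=O)OC(C)(C)C)c2c(=O)ccoc12
F5 | step 6 | (E)-3-(8-acetoxy-4-oxo-4H-chromen-5-yl)acrylic acid | CC(=O)Oc1ccc(/C=C/C(=O)O)c2c(=O)ccoc12
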